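## Structural features

Ring A is numbered C1 (butanoyl), C2 (methyl), C3 (bridge), C4 (OMe), C5 (methyl), C6 (OH). Ring B is numbered C1 (bridge), C2 (OH), C3 (methyl), C4 (OH), C5 (butanoyl), C6 (OH).

The target is an achiral diarylmethane in which two hexasubstituted benzene rings are joined by one CH2 group. Ring A is a resorcinol monomethyl ether with two methyl groups and an ortho-hydroxy ketone. Ring B is a C-methyl, C-acyl phloroglucinol. There is no stereocenter, so no stereocenters stand next to each other; the only sp3 ring carbons are transient intermediates. The fragile features are three: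

- The polyphenol is electron-rich and prone to air oxidation.
- The methylene bridge lies ortho and para to oxygen on both rings. It can be lost by ipso protonation in acid, or through quinone methides in base, until both rings carry their deactivating acyl groups.
- The single aryl methyl ether must survive whatever frees the other four oxygens.

The real difficulty is regiocontrol: twelve ring positions each need a defined substituent and five phenolic oxygens must be told apart. The key step exploits the ring B oxygens at C2, C4 and C6, which are mutually meta and alternate with carbon substituents. C2, C1, C6 and C5 can come from the vinylketene of a 3-alkoxy-4-(arylmethyl)cyclobutenone, and C3 (with its methyl) and C4 (with its oxygen) from a siloxyalkyne. C5 is then the only C–H of ring B.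

## Logic of the disconnections

**28 from 27.** The last bond cut is the O–CH3 bond at ring A C6. A methyl ether there protects that oxygen during acylation, and it is the one ether a Lewis acid can find by chelation to the C1 ketone. The gain is that 27 needs no other protecting group, because ring B is already free. The forward step must cleave one of two aryl methyl ethers; the C4 ether has no carbonyl neighbor to chelate with.

**27 from 25.** The bonds cut are ring A C1–C(=O) and ring B C5–C(=O); in the reverse sense the O–C(CH3)3 bond at ring B C6 is restored. Each ring has exactly one unsubstituted carbon, both ortho and para to oxygen donors, so double Friedel–Crafts acylation with butanoyl chloride has no regiochemical choice. The gain is eight carbons and both ketones. The forward step must acylate both rings before acid harms the bridge, and ring B must leave it with no ether. That is why 25 carries a tert-butyl ether and not a primary alkyl ether. After acylation, a primary ether at ring B C6 would sit beside a ketone already chelated by the C4 hydroxyl. As the second ortho ether it could be expected to resist BCl3, and any reagent strong enough to remove it would no longer spare the ring A C4 methoxy group. A tert-butyl ether is removed by AlCl3 within the acylation step.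

**25 from 24.** The O–Si bond at ring B C4 is cut. The silyl group is what the alkyne partner delivers, and its removal before acylation unblocks C5, which it flanks. The gain is orthogonality: fluoride touches no other group. The forward step needs buffered fluoride so that the electron-rich phenoxide is not left exposed.

**24 from 15 and 19.** The ring B bonds C2–C3, C4–C5 and C1–C2 are cut. This is the strategic cut because it resolves the three meta oxygens and their alternating carbon substituents into a four-carbon and a two-carbon piece. Ring A and the bridge carbon are already in 15. The forward step must control the orientation of the alkyne on the ketene, and 15 must open thermally below the temperature at which 19 or the tert-butyl ether degrades.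

**15 from 8 and 13.** The cyclobutenone C1–C2 and C3–C4 bonds are cut, which corresponds to cycloaddition of 13 with ketene 14 generated from 8. The polarity of both partners places the alkoxy group at C3 and the arylmethyl group at C4, which is the isomer the annulation needs. The gain is a linear acid chloride and a two-carbon ynol ether. The forward step must trap 14 faster than it dimerizes, under conditions mild enough for a tert-butyl ynol ether.

**13 from 11 from 9.** Two H–Br eliminations are reversed and the C=C bond of 9 is brominated. This takes the ynol ether back to a bulk vinyl ether. The forward steps must stay cold and basic because the tert-butyl group is acid- and heat-labile.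

**19 from 16.** The O–Si bond and the C–C bond between the two alkyne carbons are cut. The ynolate 18 arises from 16 by one-carbon homologation with LiCHBr2 and 1,2-shift of the methyl group. The gain is a commodity ester as the source of ring B C3, its methyl and C4. The forward step must silylate on oxygen and not on carbon, which the bulky silyl chloride secures.

**8 from 7 from 6 from 4.** The C–Cl bond, then the Cα–Cβ double bond formed with malonic acid, are cut. This is a two-carbon homologation of an aldehyde in two steps plus activation. The forward condensation must succeed on a di-ortho-substituted aldehyde. An intramolecular Friedel–Crafts closure of 8 is ruled out because both positions ortho to the chain are substituted.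

**4 from 2 from 1.** The aryl–CHO bond and the two O–CH3 bonds are cut. 2 is symmetric with two equivalent free positions, so formylation can give only 4. The aldehyde carbon becomes the bridge, its ortho methoxy becomes ring A C4–OMe and its para methoxy becomes the C6 oxygen.

## Other disconnections considered

**Alternative 1:** The cut is at ring A, through the C3–bridge bond and the C2–methyl bond, both made on an aryne.

- Forward step: CsF converts 3,5-dimethoxy-4-methyl-2-(trimethylsilyl)phenyl trifluoromethanesulfonate A1 into 3,5-dimethoxy-4-methylbenzyne A2. The enolate carbon of the ring B β-keto sulfone A3 adds at the aryne carbon remote from the methoxy group, the aryl anion closes onto the ketone, and the four-membered alkoxide fragments. The arene is thereby inserted into the C(O)–CH2 bond to give diaryl ketone A4.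
- In its favour: two adjacent C–C bonds form in one mild, non-acidic step, with regiochemistry set by the methoxy group beside the aryne. Ring B enters complete and protected as benzyl ethers, which hydrogenolysis removes under neutral conditions. On that point it is better than the chosen plan, which frees ring B with fluoride and a Lewis acid.
- Against it: the bridge arrives as a carbonyl and the C2 methyl as a sulfonylmethyl group. A4 therefore needs deoxygenation of a tetra-ortho-substituted, electron-rich diaryl ketone and a reductive desulfonylation. Ring A of A4 still has a free C1–H and two methyl ethers, so the Friedel–Crafts acylation and the chelation-controlled demethylation of the chosen plan are needed anyway, as is the acylation of ring B. A1 itself needs several steps.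
- Comparison: both plans join two ring-sized pieces and form two C–C bonds in the key step, so they are equal in convergence. Mechanistically the aryne route is anionic and depends on C- versus O-attack of the enolate, whereas the chosen plan is pericyclic. In step economy the aryne route is longer after its key step (two reductions and a debenzylation on top of the common endgame).

**Alternative 2:** The cut is at ring A C1–C2 and C4–C5, with ring A made as a cyclohexane-1,3-dione and aromatized later.

- Forward step: NaOEt promotes Michael addition of ethyl 3-oxopentanoate A5 to ethyl (2E)-2-[2,4,6-tris(benzyloxy)-3-methylbenzyl]but-2-enoate A6. Claisen closure of the ethyl ketone methylene onto the crotonate ester then gives dione A7.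
- In its favour: the chemistry is classical enolate chemistry with cheap reagents and no ketenes, ynol ethers or sealed tubes. The future ring A C1 already bears a carboxyl carbon, so ring A never needs a Friedel–Crafts acylation, which is a better point than in the chosen plan. After aromatization the two ring A oxygens would differ by chelation to the ester, a differentiation equal in kind to the BCl3 selectivity used here.
- Against it: A6 is an α,β-disubstituted enoate and a poor, reversible Michael acceptor. A7 has no ring CH2, so aromatization is a true dehydrogenation that must tolerate benzyl ethers and an electron-rich arene. The ester must then become a propyl ketone at a position with two ortho substituents. Four stereocenters are made only to be erased, and ring B still has to be debenzylated and acylated.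
- Comparison: structurally it builds ring A where the chosen plan builds ring B. Mechanistically it is ionic and stepwise, with an equilibrium-limited first step, against a thermal cascade. In step economy it needs an oxidation, a selective methylation and an ester-to-ketone change after the key step, and is clearly longer.

**Alternative 3:** The cut is at ring A C2–C3 and C1–C6, a Diels–Alder assembly of the whole of ring A.

- Forward step: the silyl ketene acetal diene {[(1Z,3Z)-1,3-dimethoxy-2-methyl-5-[2,4,6-tris(benzyloxy)-3-methylphenyl]penta-1,3-dien-1-yl]oxy}trimethylsilane A8 adds to hept-2-yn-4-one A9. The nucleophilic diene terminus bonds to the ynone β-carbon, and loss of methanol and of the silyl group aromatizes the adduct to A10.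
- In its favour: ring A arrives with its butanoyl group, its chelated hydroxyl and its single methoxy group in place. No acylation or ether cleavage is needed on ring A, which is better than the chosen plan in functional-group economy. Regiochemistry follows from the polarization of both partners.
- Against it: A8 is substituted at every diene carbon, reaches the s-cis form with difficulty and is hydrolytically labile. A9 is a β-alkyl ynone and only a moderate dienophile, so the cycloaddition would need forcing conditions. A8 needs a ring B building block and four or five steps of chain construction with control of enol ether geometry. A10 still requires debenzylation and acylation of ring B.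
- Comparison: structurally it is the mirror of the chosen plan (ring A made on a ring B fragment). Mechanistically both are pericyclic, but the chosen cascade uses a reactive ketene and a polarized alkyne where this one pairs a congested diene with a sluggish dienophile. It is about equal or slightly shorter after the key step (two steps against three) and longer before it.

Key step: step 10

Remark on the chemistry: the alkoxy group of the cyclobutenone and the silyl group of the alkyne are treated as spectator protecting groups (tert-butyl and triisopropylsilyl), and neither tert-butoxyacetylene nor the siloxyalkyne is assumed to be purchasable.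

## Route

Step 1
Reactants: 1 2,5-dimethylresorcinol (2,5-dimethylbenzene-1,3-diol)
Product: 2 1,3-dimethoxy-2,5-dimethylbenzene
Conditions: MeI (3 equiv), K2CO3, acetone, reflux
Reagents that add atoms: iodomethane, CI
Why: Williamson O-methylation of both phenols; the phenoxides are the only nucleophiles and the product is symmetric, so no selectivity question arises.

Step 2
Reactants: 2 1,3-dimethoxy-2,5-dimethylbenzene
Product: 4 2,4-dimethoxy-3,6-dimethylbenzaldehyde, via iminium chloride 3 (not isolated)
Conditions: POCl3, DMF, 0 → 80 °C; then aq. NaOAc
Reagents that add atoms: N,N-dimethylformamide, CN(C)C=O; water, O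
Why: Vilsmeier–Haack formylation; the two free positions of 2 are equivalent and each is ortho and para to a methoxy group, so one aldehyde should form, and the formyl group deactivates the ring against a second attack.

Step 3
Reactants: 4 2,4-dimethoxy-3,6-dimethylbenzaldehyde
Product: 6 (E)-3-(2,4-dimethoxy-3,6-dimethylphenyl)prop-2-enoic acid, via arylidenemalonic acid 5 (not isolated)
Conditions: CH2(CO2H)2, pyridine, piperidine (cat.), 100 °C
Reagents that add atoms: malonic acid, OC(=O)CC(=O)O
Why: Knoevenagel condensation with decarboxylation in the same flask (Doebner modification); the E alkene is expected under thermodynamic control and its geometry is irrelevant after step 4.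

Step 4
Reactants: 6 (E)-3-(2,4-dimethoxy-3,6-dimethylphenyl)prop-2-enoic acid
Product: 7 3-(2,4-dimethoxy-3,6-dimethylphenyl)propanoic acid
Conditions: H2 (1 atm), Pd/C, EtOAc, 25 °C
Reagents that add atoms: none
Why: Heterogeneous hydrogenation of the conjugated alkene; the arene, the ethers and the acid are inert, and there is no benzylic C–O bond to hydrogenolyze.

Step 5
Reactants: 7 3-(2,4-dimethoxy-3,6-dimethylphenyl)propanoic acid
Product: 8 3-(2,4-dimethoxy-3,6-dimethylphenyl)propanoyl chloride
Conditions: (COCl)2, DMF (cat.), CH2Cl2, 0 → 25 °C; evaporate
Reagents that add atoms: oxalyl chloride, O=C(Cl)C(Cl)=O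
Why: Standard acid chloride formation through the catalytic chloroiminium species; both ring positions ortho to the side chain are substituted, so the electron-rich arene cannot close to an indanone.

Step 6
Reactants: 9 tert-butyl vinyl ether
Product: 11 (Z)-1-bromo-2-tert-butoxyethene, via dibromide 10 (not isolated)
Conditions: Br2, pentane, −78 °C; then Et3N, −78 → 35 °C; distil
Reagents that add atoms: bromine, BrBr
Why: Bromine addition to the enol ether gives the α,β-dibromo ether 10, whose labile α-bromide ionizes and loses HBr to the amine, the classical entry to 2-bromovinyl ethers; cold, base-buffered conditions protect the tert-butyl group and either alkene isomer serves in step 7.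

Step 7
Reactants: 11 (Z)-1-bromo-2-tert-butoxyethene
Product: 13 tert-butoxyacetylene, via sodium tert-butoxyacetylide 12 (not isolated)
Conditions: NaNH2 (2.3 equiv), liq. NH3, −33 °C; then cold brine; pentane extraction, distil cold
Reagents that add atoms: none
Why: Amide-induced dehydrobromination of a 2-bromovinyl ether, as in the standard preparation of ethoxyacetylene, with the product held as acetylide 12 until the cold quench; 13 is kept cold because tert-butyl ynol ethers lose isobutene on warming.

Step 8
Reactants: 8 3-(2,4-dimethoxy-3,6-dimethylphenyl)propanoyl chloride; 13 tert-butoxyacetylene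
Product: 15 racemic 3-tert-butoxy-4-(2,4-dimethoxy-3,6-dimethylbenzyl)cyclobut-2-en-1-one, via aldoketene 14 (not isolated)
Conditions: Et3N (1.3 equiv), 13 (3 equiv), Et2O, 25 °C, 8 added over 4 h
Reagents that add atoms: none
Why: Dehydrochlorination of 8 gives ketene 14, which undergoes the regiospecific [2+2] cycloaddition of ketenes with alkoxyacetylenes (terminal alkyne carbon to the ketene carbonyl carbon), placing the alkoxy group at C3 and the arylmethyl group at C4; slow addition into excess 13 keeps 14 dilute against dimerization, and the C4 stereocenter forms racemic and is erased in step 10.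

Step 9
Reactants: 16 ethyl acetate
Product: 19 1-(triisopropylsiloxy)propyne, via lithium dibromoenolate 17 (not isolated), via lithium propynolate 18 (not isolated)
Conditions: CH2Br2, lithium 2,2,6,6-tetramethylpiperidide (2.1 equiv), THF, −78 °C, then 16; n-BuLi, −78 → 25 °C; i-Pr3SiCl, −78 → 25 °C
Reagents that add atoms: dibromomethane, BrCBr; chlorotriisopropylsilane, CC(C)[Si](Cl)(C(C)C)C(C)C
Why: Kowalski ester homologation stopped at the ynolate: LiCHBr2 adds to the ester, enolate 17 undergoes bromine–lithium exchange and 1,2-methyl shift to ynolate 18, and the bulky silyl chloride should silylate 18 on oxygen and not on carbon.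

Step 10
Reactants: 15 racemic 3-tert-butoxy-4-(2,4-dimethoxy-3,6-dimethylbenzyl)cyclobut-2-en-1-one; 19 1-(triisopropylsiloxy)propyne
Product: 24 3-tert-butoxy-2-(2,4-dimethoxy-3,6-dimethylbenzyl)-6-methyl-5-(triisopropylsiloxy)phenol, via vinylketene 20 (not isolated), via vinylcyclobutenone 21 (not isolated), via dienylketene 22 (not isolated), via cyclohexadienone 23 (not isolated)
Conditions: 19 (2 equiv), toluene, 80 → 110 °C, argon, sealed tube
Reagents that add atoms: none
Why: Heating opens 15 by conrotatory 4π electrocyclic cleavage of its C1–C4 bond to vinylketene 20. The ketene C=C bond of 20 adds 19 in a [2+2] cycloaddition to give 21, the polarized alkyne bonding through its methyl-bearing, nucleophilic carbon to the ketene carbonyl carbon. A second 4π opening of 21 gives dienylketene 22, whose 6π electrocyclic closure between the ketene carbon and the carbon carrying the arylmethyl group forms the six-membered ring as cyclohexadienone 23, and enolization gives phenol 24. The closest known reaction type is the Danheiser benzannulation of cyclobutenones with siloxyalkynes to resorcinol monosilyl ethers; the alkoxy group at C3 of the cyclobutenone supplies the third oxygen. Ring B is thus closed in a pericyclic mode, and the arylmethyl carbon ends between two oxygens while C5 stays the only ring C–H. No stereocenter remains, because the sp3 carbons of 15, 21 and 23 all become aromatic carbons. The selectivity needed is the orientation of the [2+2] step, which the oxygen substituent of 19 fixes, and a preference of 20 for the alkyne over dimerization or capture by the product phenol, which the excess of 19 and the flanked hydroxyl of 24 should secure.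

Step 11
Reactants: 24 3-tert-butoxy-2-(2,4-dimethoxy-3,6-dimethylbenzyl)-6-methyl-5-(triisopropylsiloxy)phenol
Product: 25 5-tert-butoxy-4-(2,4-dimethoxy-3,6-dimethylbenzyl)-2-methylbenzene-1,3-diol
Conditions: n-Bu4NF (1.2 equiv), AcOH (1.2 equiv), THF, 0 °C
Reagents that add atoms: none
Why: Fluoride-induced cleavage of the aryl silyl ether; acetic acid buffers the phenoxide, and the tert-butyl ether, the methyl ethers and the bridge are inert to fluoride.

Step 12
Reactants: 25 5-tert-butoxy-4-(2,4-dimethoxy-3,6-dimethylbenzyl)-2-methylbenzene-1,3-diol
Product: 27 1-[3-(5-butanoyl-2,4-dimethoxy-3,6-dimethylbenzyl)-2,4,6-trihydroxy-5-methylphenyl]butan-1-one, via triol 26 (not isolated)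
Conditions: AlCl3 (8 equiv), CH2Cl2–PhNO2, 0 °C; then PrCOCl (2.5 equiv), 0 → 25 °C; 1 M HCl
Reagents that add atoms: butanoyl chloride, CCCC(Cl)=O
Why: AlCl3 first removes the tert-butyl group and converts the phenols into aryloxyaluminum species (triol 26), which favor C- over O-acylation; the two positions open to the tert-butyl cation are each flanked by two substituents, so C-alkylation is disfavored. Friedel–Crafts acylation then takes the single unsubstituted carbon of each ring, both activated by ortho and para oxygen, and each ketone deactivates its ring against acid-induced loss of the bridge.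

Step 13
Reactants: 27 1-[3-(5-butanoyl-2,4-dimethoxy-3,6-dimethylbenzyl)-2,4,6-trihydroxy-5-methylphenyl]butan-1-one
Product: 28 1-[3-(5-butanoyl-4-hydroxy-2-methoxy-3,6-dimethylbenzyl)-2,4,6-trihydroxy-5-methylphenyl]butan-1-one (the target)
Conditions: BCl3 (6 equiv), CH2Cl2, −78 → 0 °C; then MeOH, H2O
Reagents that add atoms: none
Why: Chelation-controlled ortho-demethylation: BCl3 binds the ring A ketone and the C6 methoxy oxygen in a six-membered chelate and chloride removes that methyl group. The C4 methoxy group has no chelation partner and ring B carries no ether, so one O–CH3 bond should be cleaved; any ortho demethylation already begun under AlCl3 in step 12 leads to the same product.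

## Compound list

1 | 2,5-dimethylresorcinol | Cc1cc(O)c(C)c(O)c1 | starting material
2 | 1,3-dimethoxy-2,5-dimethylbenzene | COc1cc(C)cc(OC)c1C | intermediate
3 | [(2,4-dimethoxy-3,6-dimethylphenyl)methylidene]dimethylammonium chloride | C[N+](C)=Cc1c(C)cc(OC)c(C)c1OC.[Cl-] | intermediate
4 | 2,4-dimethoxy-3,6-dimethylbenzaldehyde | O=Cc1c(C)cc(OC)c(C)c1OC | intermediate
5 | 2-[(2,4-dimethoxy-3,6-dimethylphenyl)methylidene]propanedioic acid | OC(=O)C(=Cc1c(C)cc(OC)c(C)c1OC)C(O)=O | intermediate
6 | (E)-3-(2,4-dimethoxy-3,6-dimethylphenyl)prop-2-enoic acid | OC(=O)/C=C/c1c(C)cc(OC)c(C)c1OC | intermediate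
7 | 3-(2,4-dimethoxy-3,6-dimethylphenyl)propanoic acid | OC(=O)CCc1c(C)cc(OC)c(C)c1OC | intermediate
8 | 3-(2,4-dimethoxy-3,6-dimethylphenyl)propanoyl chloride | ClC(=O)CCc1c(C)cc(OC)c(C)c1OC | intermediate
9 | tert-butyl vinyl ether | C=COC(C)(C)C | starting material
10 | 1,2-dibromo-1-tert-butoxyethane (racemic) | BrCC(Br)OC(C)(C)C | intermediate
11 | (Z)-1-bromo-2-tert-butoxyethene | Br/C=C\OC(C)(C)C | intermediate
12 | sodium tert-butoxyacetylide | [Na+].[C-]#COC(C)(C)C | intermediate
13 | tert-butoxyacetylene | C#COC(C)(C)C | intermediate
14 | 3-(2,4-dimethoxy-3,6-dimethylphenyl)prop-1-en-1-one (aldoketene) | O=C=CCc1c(C)cc(OC)c(C)c1OC | intermediate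
15 | 3-tert-butoxy-4-(2,4-dimethoxy-3,6-dimethylbenzyl)cyclobut-2-en-1-one (racemic) | CC(C)(C)OC1=CC(=O)C1Cc1c(C)cc(OC)c(C)c1OC | intermediate
16 | ethyl acetate | CCOC(C)=O | starting material
17 | lithium 1,1-dibromoprop-1-en-2-olate | [Li+].[O-]C(C)=C(Br)Br | intermediate
18 | lithium prop-1-yn-1-olate | [Li+].[O-]C#CC | intermediate
19 | 1-(triisopropylsiloxy)propyne | CC#CO[Si](C(C)C)(C(C)C)C(C)C | intermediate
20 | (3Z)-3-tert-butoxy-5-(2,4-dimethoxy-3,6-dimethylphenyl)penta-1,3-dien-1-one | O=C=C/C(OC(C)(C)C)=C/Cc1c(C)cc(OC)c(C)c1OC | intermediate
21 | 4-[(1Z)-1-tert-butoxy-3-(2,4-dimethoxy-3,6-dimethylphenyl)prop-1-en-1-yl]-2-methyl-3-(triisopropylsiloxy)cyclobut-2-en-1-one (racemic) | CC1=C(O[Si](C(C)C)(C(C)C)C(C)C)C(/C(OC(C)(C)C)=C/Cc2c(C)cc(OC)c(C)c2OC)C1=O | intermediate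
22 | (3E,5Z)-5-tert-butoxy-7-(2,4-dimethoxy-3,6-dimethylphenyl)-2-methyl-3-(triisopropylsiloxy)hepta-1,3,5-trien-1-one | O=C=C(C)/C(O[Si](C(C)C)(C(C)C)C(C)C)=C\C(OC(C)(C)C)=C\Cc1c(C)cc(OC)c(C)c1OC | intermediate
23 | 5-tert-butoxy-6-(2,4-dimethoxy-3,6-dimethylbenzyl)-2-methyl-3-(triisopropylsiloxy)cyclohexa-2,4-dien-1-one (racemic) | CC1=C(O[Si](C(C)C)(C(C)C)C(C)C)C=C(OC(C)(C)C)C(Cc2c(C)cc(OC)c(C)c2OC)C1=O | intermediate
24 | 3-tert-butoxy-2-(2,4-dimethoxy-3,6-dimethylbenzyl)-6-methyl-5-(triisopropylsiloxy)phenol | CC(C)(C)Oc1cc(O[Si](C(C)C)(C(C)C)C(C)C)c(C)c(O)c1Cc1c(C)cc(OC)c(C)c1OC | intermediate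
25 | 5-tert-butoxy-4-(2,4-dimethoxy-3,6-dimethylbenzyl)-2-methylbenzene-1,3-diol | CC(C)(C)Oc1cc(O)c(C)c(O)c1Cc1c(C)cc(OC)c(C)c1OC | intermediate
26 | 2-(2,4-dimethoxy-3,6-dimethylbenzyl)-4-methylbenzene-1,3,5-triol | Cc1c(O)cc(O)c(Cc2c(C)cc(OC)c(C)c2OC)c1O | intermediate
27 | 1-[3-(5-butanoyl-2,4-dimethoxy-3,6-dimethylbenzyl)-2,4,6-trihydroxy-5-methylphenyl]butan-1-one | CCCC(=O)c1c(C)c(Cc2c(O)c(C)c(O)c(C(=O)CCC)c2O)c(OC)c(C)c1OC | intermediate
28 | 1-[3-(5-butanoyl-4-hydroxy-2-methoxy-3,6-dimethylbenzyl)-2,4,6-trihydroxy-5-methylphenyl]butan-1-one | CCCC(=O)c1c(C)c(Cc2c(O)c(C)c(O)c(C(=O)CCC)c2O)c(OC)c(C)c1O | target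

## Step count and least certain steps

Total step count: 13. Longest linear sequence: 10 steps (steps 1, 2, 3, 4, 5, 8, 10, 11, 12, 13). Steps 6 and 7 and step 9 are side branches that supply 13 and 19.

**Step 10 (key step).** The cyclobutenone is a vinylogous ester and may open to the vinylketene only at temperatures at which the siloxyalkyne isomerizes or the tert-butyl ether loses isobutene. The vinylketene may also dimerize or be captured by the product phenol before the alkyne adds. The fallback gives up the annulation and joins the rings by electrophilic substitution. It sets out from 4: reduction with NaBH4 in methanol gives (2,4-dimethoxy-3,6-dimethylphenyl)methanol F1. F1 is added slowly to an excess of commercial 2-methylbenzene-1,3,5-triol with catalytic TsOH in dioxane at 25 °C. The dimethoxybenzyl cation should alkylate one of the two equivalent free carbons of the triol, so no regiochemical question arises, and the excess of triol limits double benzylation. The product is 26, now isolated, and the fallback comes back to the route at 26, which is acylated under the conditions of step 12 to 27.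

**Step 8.** tert-Butoxyacetylene may fragment to ketene and isobutene, or be protonated by the ammonium salt, before it intercepts the aldoketene, and dimerization of the aldoketene then takes over. The fallback sets out from 8 and changes the ynol ether and, with it, the endgame.

- The cycloaddition is run with commercial, thermally robust ethoxyacetylene (Et3N, Et2O, 25 °C) to give 3-ethoxy-4-(2,4-dimethoxy-3,6-dimethylbenzyl)cyclobut-2-en-1-one F2.
- Annulation of F2 with 19 as in step 10 should give 3-ethoxy-2-(2,4-dimethoxy-3,6-dimethylbenzyl)-6-methyl-5-(triisopropylsiloxy)phenol F3.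
- Buffered fluoride gives 5-ethoxy-4-(2,4-dimethoxy-3,6-dimethylbenzyl)-2-methylbenzene-1,3-diol F4.
- Double Friedel–Crafts butanoylation gives 1-[3-(5-butanoyl-2,4-dimethoxy-3,6-dimethylbenzyl)-2-ethoxy-4,6-dihydroxy-5-methylphenyl]butan-1-one F5.
- Because the ring B ketone of F5 is chelated by the C4 hydroxyl, the two phenols are first masked (Ac2O, pyridine, DMAP) as 4-butanoyl-6-(5-butanoyl-2,4-dimethoxy-3,6-dimethylbenzyl)-5-ethoxy-2-methyl-1,3-phenylene diacetate F6.
- BCl3 should then remove the ethyl group and the ring A C6 methyl group, each through a ketone–ether chelate, to give 4-butanoyl-6-(5-butanoyl-4-hydroxy-2-methoxy-3,6-dimethylbenzyl)-5-hydroxy-2-methyl-1,3-phenylene diacetate F7.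
- K2CO3 in methanol cleaves the acetates, and the fallback comes back to the route at 28.

The price is two more operations after the annulation than in the main route.

**Step 12.** Before both rings are deactivated, ipso protonation or ipso acylation at the bridge-bearing carbons may cut or scramble the diarylmethane. The second acylation, on ring A, may also stop short, and phenol esters may form. The fallback separates the two acylations and uses a nitrile for the first. It sets out from 25: Houben–Hoesch reaction (butyronitrile, ZnCl2, HCl, Et2O, 0 °C; then hot water) should acylate only the phloroglucinol ring, with loss of the tert-butyl group under the same acid, to give 1-[3-(2,4-dimethoxy-3,6-dimethylbenzyl)-2,4,6-trihydroxy-5-methylphenyl]butan-1-one F8. With ring B deactivated and the bridge stabilized, ring A is acylated with butanoyl chloride and TiCl4 in CH2Cl2 at low temperature, and the fallback comes back to the route at 27.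

**Step 3.** The aldehyde has two ortho substituents and is electron-rich, so condensation may be slow, and at the temperature needed the cinnamic acid may decarboxylate to a styrene. The fallback replaces the condensation with an olefination. It sets out from 4: Horner–Wadsworth–Emmons reaction with triethyl phosphonoacetate and NaH in THF gives ethyl (E)-3-(2,4-dimethoxy-3,6-dimethylphenyl)prop-2-enoate F9. Hydrogenation (H2, Pd/C) gives ethyl 3-(2,4-dimethoxy-3,6-dimethylphenyl)propanoate F10, and saponification with LiOH in aqueous THF comes back to the route at 7, at the cost of one extra step.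

## Further compounds

F1 | step 10 | (2,4-dimethoxy-3,6-dimethylphenyl)methanol | OCc1c(C)cc(OC)c(C)c1OC
F2 | step 8 | 3-ethoxy-4-(2,4-dimethoxy-3,6-dimethylbenzyl)cyclobut-2-en-1-one (racemic) | CCOC1=CC(=O)C1Cc1c(C)cc(OC)c(C)c1OC
F3 | step 8 | 3-ethoxy-2-(2,4-dimethoxy-3,6-dimethylbenzyl)-6-methyl-5-(triisopropylsiloxy)phenol | CCOc1cc(O[Si](C(C)C)(C(C)C)C(C)C)c(C)c(O)c1Cc1c(C)cc(OC)c(C)c1OC
F4 | step 8 | 5-ethoxy-4-(2,4-dimethoxy-3,6-dimethylbenzyl)-2-methylbenzene-1,3-diol | CCOc1cc(O)c(C)c(O)c1Cc1c(C)cc(OC)c(C)c1OC
F5 | step 8 | 1-[3-(5-butanoyl-2,4-dimethoxy-3,6-dimethylbenzyl)-2-ethoxy-4,6-dihydroxy-5-methylphenyl]butan-1-one | CCCC(=O)c1c(C)c(Cc2c(O)c(C)c(O)c(C(=O)CCC)c2OCC)c(OC)c(C)c1OC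
F6 | step 8 | 4-butanoyl-6-(5-butanoyl-2,4-dimethoxy-3,6-dimethylbenzyl)-5-ethoxy-2-methyl-1,3-phenylene diacetate | CCCC(=O)c1c(C)c(Cc2c(OC(C)=O)c(C)c(OC(C)=O)c(C(=O)CCC)c2OCC)c(OC)c(C)c1OC
F7 | step 8 | 4-butanoyl-6-(5-butanoyl-4-hydroxy-2-methoxy-3,6-dimethylbenzyl)-5-hydroxy-2-methyl-1,3-phenylene diacetate | CCCC(=O)c1c(C)c(Cc2c(OC(C)=O)c(C)c(OC(C)=O)c(C(=O)CCC)c2O)c(OC)c(C)c1O
F8 | step 12 | 1-[3-(2,4-dimethoxy-3,6-dimethylbenzyl)-2,4,6-trihydroxy-5-methylphenyl]butan-1-one | CCCC(=O)c1c(O)c(C)c(O)c(Cc2c(C)cc(OC)c(C)c2OC)c1O
F9 | step 3 | ethyl (E)-3-(2,4-dimethoxy-3,6-dimethylphenyl)prop-2-enoate | CCOC(=O)/C=C/c1c(C)cc(OC)c(C)c1OC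
F10 | step 3 | ethyl 3-(2,4-dimethoxy-3,6-dimethylphenyl)propanoate | CCOC(=O)CCc1c(C)cc(OC)c(C)c1OC
A1 | alternative 1 | 3,5-dimethoxy-4-methyl-2-(trimethylsilyl)phenyl trifluoromethanesulfonate | COc1cc(OS(=O)(=O)C(F)(F)F)c([Si](C)(C)C)c(OC)c1C
A2 | alternative 1 | 3,5-dimethoxy-4-methylbenzyne | COC1=C(C)C(OC)=CC#C1
A3 | alternative 1 | 2-(phenylsulfonyl)-1-[2,4,6-tris(benzyloxy)-3-methylphenyl]ethan-1-one | Cc1c(OCc2ccccc2)cc(OCc2ccccc2)c(C(=O)CS(=O)(=O)c2ccccc2)c1OCc1ccccc1
A4 | alternative 1 | [2,4-dimethoxy-3-methyl-6-(phenylsulfonylmethyl)phenyl][2,4,6-tris(benzyloxy)-3-methylphenyl]methanone | COc1cc(CS(=O)(=O)c2ccccc2)c(C(=O)c2c(OCc3ccccc3)c(C)c(OCc3ccccc3)cc2OCc2ccccc2)c(OC)c1C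
A5 | alternative 2 | ethyl 3-oxopentanoate | CCC(=O)CC(=O)OCC
A6 | alternative 2 | ethyl (2E)-2-[2,4,6-tris(benzyloxy)-3-methylbenzyl]but-2-enoate | C/C=C(\Cc1c(OCc2ccccc2)c(C)c(OCc2ccccc2)cc1OCc1ccccc1)C(=O)OCC
A7 | alternative 2 | ethyl 3,6-dimethyl-2,4-dioxo-5-[2,4,6-tris(benzyloxy)-3-methylbenzyl]cyclohexane-1-carboxylate (mixture of diastereomers and enol forms) | CCOC(=O)C1C(C)C(Cc2c(OCc3ccccc3)c(C)c(OCc3ccccc3)cc2OCc2ccccc2)C(=O)C(C)C1=O
A8 | alternative 3 | {[(1Z,3Z)-1,3-dimethoxy-2-methyl-5-[2,4,6-tris(benzyloxy)-3-methylphenyl]penta-1,3-dien-1-yl]oxy}trimethylsilane | CO/C(O[Si](C)(C)C)=C(C)/C(OC)=C/Cc1c(OCc2ccccc2)c(C)c(OCc2ccccc2)cc1OCc1ccccc1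
A9 | alternative 3 | hept-2-yn-4-one | CC#CC(=O)CCC
A10 | alternative 3 | 1-{2-hydroxy-4-methoxy-3,6-dimethyl-5-[2,4,6-tris(benzyloxy)-3-methylbenzyl]phenyl}butan-1-one | CCCC(=O)c1c(C)c(Cc2c(OCc3ccccc3)c(C)c(OCc3ccccc3)cc2OCc2ccccc2)c(OC)c(C)c1O
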